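The target is cut between the stereogenic CH that bears the isopropenyl group and the allylic CH2 of the (E)-trisubstituted olefin. The feature used is that this CH is allylic to the isopropenyl C=C: the isopropenyl carbon is carried as an acyl carbon, so the CH becomes an enolate carbon, while its partner CH2 is a primary allylic bromide. The key step, an auxiliary-controlled alkylation of the sodium enolate of an (R)-4-benzyloxazolidinone imide that already holds the furan ring and the (Z)-enoate with the C15 (E,E)-allylic bromide, joins both halves and sets the (S) centre in one operation. The acyl group is then turned into isopropenyl by way of a thioester and a methyl ketone.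

Key step: step 12

Remark: the (R)-configured auxiliary is chosen because alkylation anti to its benzyl group should give the (S) centre; bases, MeI/Zn and solvents are taken as commercial.

Step 1
Reactants: 1 geranyl acetate
Product: 3 (2E)-3-methyl-6-oxohex-2-en-1-yl acetate, via ozonide 2 (not isolated)
Conditions: O3 (about 1 equiv), CH2Cl2, −78 °C; then PPh3, −78 °C → rt
Reagents that add atoms: ozone, O=[O+][O-]
Why: Chemoselective ozonolysis, in which the electron-rich 6,7-olefin should be cleaved faster than the 2,3-olefin deactivated by the allylic acetate, with PPh3 reducing the ozonide to the aldehyde.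

Step 2
Reactants: 4 (diethoxyphosphoryl)acetic acid, 5 2-(trimethylsilyl)ethanol
Product: 6 2-(trimethylsilyl)ethyl (diethoxyphosphoryl)acetate
Conditions: DCC, DMAP (cat.), CH2Cl2, 0 °C → rt
Reagents that add atoms: none
Why: Steglich esterification of the acid with the primary alcohol installs the fluoride-labile ester that later frees the acid beside the methyl ester.

Step 3
Reactants: 6 2-(trimethylsilyl)ethyl (diethoxyphosphoryl)acetate, 7 5-bromo-2-methylpent-2-ene
Product: 9 2-(trimethylsilyl)ethyl 2-(diethoxyphosphoryl)-6-methylhept-5-enoate, via sodium carbanion 8 (not isolated)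
Conditions: NaH, DMF, 0 °C; then 7, 50 °C
Reagents that add atoms: none
Why: SN2 C-alkylation of the sodium phosphonoacetate carbanion with the primary bromide attaches the 4-methylpent-3-enyl side chain.

Step 4
Reactants: 9 2-(trimethylsilyl)ethyl 2-(diethoxyphosphoryl)-6-methylhept-5-enoate, 3 (2E)-3-methyl-6-oxohex-2-en-1-yl acetate
Product: 11 2-(trimethylsilyl)ethyl (2E,6E)-8-acetoxy-6-methyl-2-(4-methylpent-3-en-1-yl)octa-2,6-dienoate, via sodium carbanion 10 (not isolated)
Conditions: NaH, THF, 0 °C; then 3, 0 °C → rt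
Reagents that add atoms: none
Why: Horner–Wadsworth–Emmons olefination, in which the unbranched aldehyde and the α-alkyl phosphonate should favour the E-enoate (chain trans to the ester), the minor Z isomer being removed by chromatography.

Step 5
Reactants: 11 2-(trimethylsilyl)ethyl (2E,6E)-8-acetoxy-6-methyl-2-(4-methylpent-3-en-1-yl)octa-2,6-dienoate
Product: 12 2-(trimethylsilyl)ethyl (2E,6E)-8-hydroxy-6-methyl-2-(4-methylpent-3-en-1-yl)octa-2,6-dienoate
Conditions: K2CO3 (cat.), MeOH, 0 °C
Reagents that add atoms: none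
Why: Base-catalysed transesterification removes the primary acetate much faster than methanol can exchange at the hindered conjugated silylethyl ester.

Step 6
Reactants: 12 2-(trimethylsilyl)ethyl (2E,6E)-8-hydroxy-6-methyl-2-(4-methylpent-3-en-1-yl)octa-2,6-dienoate
Product: 13 2-(trimethylsilyl)ethyl (2E,6E)-8-bromo-6-methyl-2-(4-methylpent-3-en-1-yl)octa-2,6-dienoate
Conditions: CBr4, PPh3, CH2Cl2, 0 °C
Reagents that add atoms: carbon tetrabromide, BrC(Br)(Br)Br
Why: Appel bromination of the primary allylic alcohol is an SN2 displacement that should keep the E geometry of the adjacent olefin.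

Step 7
Reactants: 14 3-bromofuran, 15 oxetane
Product: 17 3-(furan-3-yl)propan-1-ol, via furan-3-yllithium 16 (not isolated)
Conditions: n-BuLi, THF, −78 °C; then 15, BF3·OEt2, −78 °C
Reagents that add atoms: none
Why: Bromine–lithium exchange followed by BF3-assisted ring opening of oxetane by the aryllithium, the low temperature keeping the 3-lithio species from isomerising to the 2-lithio isomer.

Step 8
Reactants: 17 3-(furan-3-yl)propan-1-ol
Product: 18 3-(furan-3-yl)propanal
Conditions: Dess–Martin periodinane, NaHCO3, CH2Cl2, 0 °C → rt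
Reagents that add atoms: none
Why: Dess–Martin oxidation under buffered conditions should give the aldehyde without touching the acid-sensitive furan.

Step 9
Reactants: 19 (4R)-4-benzyl-1,3-oxazolidin-2-one, 20 4-bromobutanoyl chloride
Product: 22 (4R)-4-benzyl-3-(4-bromobutanoyl)-1,3-oxazolidin-2-one, via lithiated oxazolidinone 21 (not isolated)
Conditions: n-BuLi, THF, −78 °C; then 20, −78 → 0 °C
Reagents that add atoms: none
Why: N-acylation of the lithiated auxiliary by the acid chloride (acyl substitution), which leaves the stereocentre of the auxiliary untouched.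

Step 10
Reactants: 23 methyl [bis(2,2,2-trifluoroethoxy)phosphoryl]acetate, 22 (4R)-4-benzyl-3-(4-bromobutanoyl)-1,3-oxazolidin-2-one
Product: 25 methyl 6-[(4R)-4-benzyl-2-oxo-1,3-oxazolidin-3-yl]-2-[bis(2,2,2-trifluoroethoxy)phosphoryl]-6-oxohexanoate, via sodium carbanion 24 (not isolated)
Conditions: NaH (slightly less than 1 equiv relative to 23), DMF, 0 °C; then 22, NaI (cat.), rt → 40 °C
Reagents that add atoms: none
Why: Finkelstein-assisted SN2 alkylation of the stabilised phosphonoacetate carbanion, which is too weakly basic to enolise the imide.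

Step 11
Reactants: 25 methyl 6-[(4R)-4-benzyl-2-oxo-1,3-oxazolidin-3-yl]-2-[bis(2,2,2-trifluoroethoxy)phosphoryl]-6-oxohexanoate, 18 3-(furan-3-yl)propanal
Product: 27 methyl (2Z)-2-{4-[(4R)-4-benzyl-2-oxo-1,3-oxazolidin-3-yl]-4-oxobutyl}-5-(furan-3-yl)pent-2-enoate, via potassium carbanion 26 (not isolated)
Conditions: KN(SiMe3)2 (1.0 equiv), 18-crown-6, THF, −78 °C; then 18, −78 °C
Reagents that add atoms: none
Why: Still–Gennari olefination, in which the electron-poor bis(trifluoroethyl) phosphonate under dissociating conditions should give the kinetic Z-enoate (ester cis to the furylethyl chain).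

Step 12
Reactants: 27 methyl (2Z)-2-{4-[(4R)-4-benzyl-2-oxo-1,3-oxazolidin-3-yl]-4-oxobutyl}-5-(furan-3-yl)pent-2-enoate, 13 2-(trimethylsilyl)ethyl (2E,6E)-8-bromo-6-methyl-2-(4-methylpent-3-en-1-yl)octa-2,6-dienoate
Product: 29 2-(trimethylsilyl)ethyl (2E,6E,9S,12Z)-9-{[(4R)-4-benzyl-2-oxo-1,3-oxazolidin-3-yl]carbonyl}-15-(furan-3-yl)-12-(methoxycarbonyl)-6-methyl-2-(4-methylpent-3-en-1-yl)pentadeca-2,6,12-trienoate, via sodium Z-enolate 28 (not isolated)
Conditions: NaN(SiMe3)2 (1.25 equiv), 27 (1.3 equiv), THF, −78 °C; then 13 (1.0 equiv), −78 → −40 °C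
Reagents that add atoms: none
Why: NaN(SiMe3)2 removes a proton from the imide CH2, the most acidic C–H of 27, to give the chelated sodium Z-enolate 28, which displaces bromide from the primary allylic carbon of 13 in an SN2 reaction. The closest known reaction type is the Evans asymmetric alkylation of N-acyloxazolidinone sodium enolates with allylic halides. No ring is closed. The new (S) centre is controlled by the (R)-4-benzyl group of the auxiliary, which blocks one face of the chelated Z-enolate so that the bromide enters anti to it. The step needs enolisation of the imide beside a conjugated methyl ester and reaction of the enolate with the bromide only; the acidity gap between the imide CH2 and the γ-CH2 of the enoate, the low temperature at which a chelated imide enolate should not add to esters, and the unhindered primary allylic CH2 (no SN2' path, E geometry kept) secure this.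

Step 13
Reactants: 29 2-(trimethylsilyl)ethyl (2E,6E,9S,12Z)-9-{[(4R)-4-benzyl-2-oxo-1,3-oxazolidin-3-yl]carbonyl}-15-(furan-3-yl)-12-(methoxycarbonyl)-6-methyl-2-(4-methylpent-3-en-1-yl)pentadeca-2,6,12-trienoate
Product: 30 2-(trimethylsilyl)ethyl (2E,6E,9S,12Z)-9-[(ethylsulfanyl)carbonyl]-15-(furan-3-yl)-12-(methoxycarbonyl)-6-methyl-2-(4-methylpent-3-en-1-yl)pentadeca-2,6,12-trienoate
Conditions: EtSH, n-BuLi (gives LiSEt), THF, −78 → 0 °C
Reagents that add atoms: ethanethiol, CCS
Why: Thiolate attack at the exocyclic imide carbonyl (acyl substitution) should give the thioester without epimerising the α-centre and frees the auxiliary, the hindered conjugated esters being far less electrophilic.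

Step 14
Reactants: 30 2-(trimethylsilyl)ethyl (2E,6E,9S,12Z)-9-[(ethylsulfanyl)carbonyl]-15-(furan-3-yl)-12-(methoxycarbonyl)-6-methyl-2-(4-methylpent-3-en-1-yl)pentadeca-2,6,12-trienoate
Product: 31 2-(trimethylsilyl)ethyl (2E,6E,9S,12Z)-9-acetyl-15-(furan-3-yl)-12-(methoxycarbonyl)-6-methyl-2-(4-methylpent-3-en-1-yl)pentadeca-2,6,12-trienoate
Conditions: MeZnI (from MeI and Zn(Cu)), PdCl2(PPh3)2 (cat.), toluene/THF, rt
Reagents that add atoms: methylzinc iodide, C[Zn]I
Why: Fukuyama coupling of the thioester with the organozinc reagent should give the methyl ketone under neutral conditions that tolerate both esters and do not epimerise the α-centre.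

Step 15
Reactants: 31 2-(trimethylsilyl)ethyl (2E,6E,9S,12Z)-9-acetyl-15-(furan-3-yl)-12-(methoxycarbonyl)-6-methyl-2-(4-methylpent-3-en-1-yl)pentadeca-2,6,12-trienoate
Product: 32 2-(trimethylsilyl)ethyl (2E,6E,9S)-9-[(3Z)-6-(furan-3-yl)-3-(methoxycarbonyl)hex-3-en-1-yl]-6,10-dimethyl-2-(4-methylpent-3-en-1-yl)undeca-2,6,10-trienoate
Conditions: Zn, CH2Br2, TiCl4, THF/CH2Cl2, 0 °C → rt
Reagents that add atoms: dibromomethane, BrCBr
Why: Takai–Lombardo methylenation, whose non-basic zinc–titanium methylene reagent should convert the enolisable ketone into the isopropenyl group without epimerisation and without attacking the esters.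

Step 16
Reactants: 32 2-(trimethylsilyl)ethyl (2E,6E,9S)-9-[(3Z)-6-(furan-3-yl)-3-(methoxycarbonyl)hex-3-en-1-yl]-6,10-dimethyl-2-(4-methylpent-3-en-1-yl)undeca-2,6,10-trienoate
Product: 33 (2E,6E,9S)-9-[(3Z)-6-(furan-3-yl)-3-(methoxycarbonyl)hex-3-en-1-yl]-6,10-dimethyl-2-(4-methylpent-3-en-1-yl)undeca-2,6,10-trienoic acid
Conditions: Bu4NF, THF, 0 °C → rt; then cold dilute aqueous HCl to pH 4
Reagents that add atoms: none
Why: Fluoride-induced β-elimination of the 2-(trimethylsilyl)ethyl ester should release the acid while the methyl ester, the furan and all olefins stay untouched.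

Compound list
1 | geranyl acetate, (2E)-3,7-dimethylocta-2,6-dien-1-yl acetate | CC(C)=CCC/C(C)=C/COC(C)=O | starting material
2 | ozonide (1,2,4-trioxolane) of 1 at the 6,7-olefin, formed in the flask | CC(=O)OC/C=C(\C)CCC1OOC(C)(C)O1 | intermediate
3 | (2E)-3-methyl-6-oxohex-2-en-1-yl acetate | CC(=O)OC/C=C(\C)CCC=O | intermediate
4 | (diethoxyphosphoryl)acetic acid | CCOP(=O)(OCC)CC(=O)O | starting material
5 | 2-(trimethylsilyl)ethanol | OCC[Si](C)(C)C | starting material
6 | 2-(trimethylsilyl)ethyl (diethoxyphosphoryl)acetate | CCOP(=O)(OCC)CC(=O)OCC[Si](C)(C)C | intermediate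
7 | 5-bromo-2-methylpent-2-ene | CC(C)=CCCBr | starting material
8 | sodium carbanion of 6, formed in the flask | [Na+].CCOP(=O)(OCC)[CH-]C(=O)OCC[Si](C)(C)C | intermediate
9 | 2-(trimethylsilyl)ethyl 2-(diethoxyphosphoryl)-6-methylhept-5-enoate (racemic) | CCOP(=O)(OCC)C(CCC=C(C)C)C(=O)OCC[Si](C)(C)C | intermediate
10 | sodium carbanion of 9, formed in the flask | [Na+].CCOP(=O)(OCC)[C-](CCC=C(C)C)C(=O)OCC[Si](C)(C)C | intermediate
11 | 2-(trimethylsilyl)ethyl (2E,6E)-8-acetoxy-6-methyl-2-(4-methylpent-3-en-1-yl)octa-2,6-dienoate | CC(=O)OC/C=C(\C)CC/C=C(\CCC=C(C)C)C(=O)OCC[Si](C)(C)C | intermediate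
12 | 2-(trimethylsilyl)ethyl (2E,6E)-8-hydroxy-6-methyl-2-(4-methylpent-3-en-1-yl)octa-2,6-dienoate | OC/C=C(\C)CC/C=C(\CCC=C(C)C)C(=O)OCC[Si](C)(C)C | intermediate
13 | 2-(trimethylsilyl)ethyl (2E,6E)-8-bromo-6-methyl-2-(4-methylpent-3-en-1-yl)octa-2,6-dienoate | BrC/C=C(\C)CC/C=C(\CCC=C(C)C)C(=O)OCC[Si](C)(C)C | intermediate
14 | 3-bromofuran | Brc1ccoc1 | starting material
15 | oxetane | C1COC1 | starting material
16 | furan-3-yllithium, formed in the flask | [Li]c1ccoc1 | intermediate
17 | 3-(furan-3-yl)propan-1-ol | OCCCc1ccoc1 | intermediate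
18 | 3-(furan-3-yl)propanal | O=CCCc1ccoc1 | intermediate
19 | (4R)-4-benzyl-1,3-oxazolidin-2-one | O=C1N[C@H](Cc2ccccc2)CO1 | starting material
20 | 4-bromobutanoyl chloride | O=C(Cl)CCCBr | starting material
21 | N-lithio derivative of 19, formed in the flask | [Li]N1[C@H](Cc2ccccc2)COC1=O | intermediate
22 | (4R)-4-benzyl-3-(4-bromobutanoyl)-1,3-oxazolidin-2-one | O=C1OC[C@@H](Cc2ccccc2)N1C(=O)CCCBr | intermediate
23 | methyl [bis(2,2,2-trifluoroethoxy)phosphoryl]acetate | COC(=O)CP(=O)(OCC(F)(F)F)OCC(F)(F)F | starting material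
24 | sodium carbanion of 23, formed in the flask | [Na+].COC(=O)[CH-]P(=O)(OCC(F)(F)F)OCC(F)(F)F | intermediate
25 | methyl 6-[(4R)-4-benzyl-2-oxo-1,3-oxazolidin-3-yl]-2-[bis(2,2,2-trifluoroethoxy)phosphoryl]-6-oxohexanoate (both epimers at C-2) | O=C1OC[C@@H](Cc2ccccc2)N1C(=O)CCCC(C(=O)OC)P(=O)(OCC(F)(F)F)OCC(F)(F)F | intermediate
26 | potassium carbanion of 25, formed in the flask | [K+].O=C1OC[C@@H](Cc2ccccc2)N1C(=O)CCC[C-](C(=O)OC)P(=O)(OCC(F)(F)F)OCC(F)(F)F | intermediate
27 | methyl (2Z)-2-{4-[(4R)-4-benzyl-2-oxo-1,3-oxazolidin-3-yl]-4-oxobutyl}-5-(furan-3-yl)pent-2-enoate | O=C1OC[C@@H](Cc2ccccc2)N1C(=O)CCC/C(=C/CCc1ccoc1)C(=O)OC | intermediate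
28 | sodium Z-enolate of 27, formed in the flask | [Na+].[O-]/C(=C\CC/C(=C/CCc1ccoc1)C(=O)OC)N1[C@H](Cc2ccccc2)COC1=O | intermediate
29 | 2-(trimethylsilyl)ethyl (2E,6E,9S,12Z)-9-{[(4R)-4-benzyl-2-oxo-1,3-oxazolidin-3-yl]carbonyl}-15-(furan-3-yl)-12-(methoxycarbonyl)-6-methyl-2-(4-methylpent-3-en-1-yl)pentadeca-2,6,12-trienoate | O=C1OC[C@@H](Cc2ccccc2)N1C(=O)[C@H](C/C=C(\C)CC/C=C(\CCC=C(C)C)C(=O)OCC[Si](C)(C)C)CC/C(=C/CCc1ccoc1)C(=O)OC | intermediate
30 | 2-(trimethylsilyl)ethyl (2E,6E,9S,12Z)-9-[(ethylsulfanyl)carbonyl]-15-(furan-3-yl)-12-(methoxycarbonyl)-6-methyl-2-(4-methylpent-3-en-1-yl)pentadeca-2,6,12-trienoate | CCSC(=O)[C@H](C/C=C(\C)CC/C=C(\CCC=C(C)C)C(=O)OCC[Si](C)(C)C)CC/C(=C/CCc1ccoc1)C(=O)OC | intermediate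
31 | 2-(trimethylsilyl)ethyl (2E,6E,9S,12Z)-9-acetyl-15-(furan-3-yl)-12-(methoxycarbonyl)-6-methyl-2-(4-methylpent-3-en-1-yl)pentadeca-2,6,12-trienoate | CC(=O)[C@H](C/C=C(\C)CC/C=C(\CCC=C(C)C)C(=O)OCC[Si](C)(C)C)CC/C(=C/CCc1ccoc1)C(=O)OC | intermediate
32 | 2-(trimethylsilyl)ethyl (2E,6E,9S)-9-[(3Z)-6-(furan-3-yl)-3-(methoxycarbonyl)hex-3-en-1-yl]-6,10-dimethyl-2-(4-methylpent-3-en-1-yl)undeca-2,6,10-trienoate | C=C(C)[C@H](C/C=C(\C)CC/C=C(\CCC=C(C)C)C(=O)OCC[Si](C)(C)C)CC/C(=C/CCc1ccoc1)C(=O)OC | intermediate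
33 | (2E,6E,9S)-9-[(3Z)-6-(furan-3-yl)-3-(methoxycarbonyl)hex-3-en-1-yl]-6,10-dimethyl-2-(4-methylpent-3-en-1-yl)undeca-2,6,10-trienoic acid | C=C(C)[C@H](C/C=C(\C)CC/C=C(\CCC=C(C)C)C(=O)O)CC/C(=C/CCc1ccoc1)C(=O)OC | target

Total step count: 16 steps.
Longest linear sequence: 10 steps (steps 2, 3, 4, 5, 6, 12, 13, 14, 15, 16).

Steps most likely to fail

Step 12. Enolate 28 may close onto its own methyl ester in a Dieckmann-type ring closure or exchange protons with the enoate, so that alkylation stays incomplete and the facial selectivity erodes. The fallback moves the fragment union in front of the olefination. It sets out from phosphonate imide 25 and bromide 13. Imide 25 is deprotonated twice (NaN(SiMe3)2, 2.1 equiv, THF, −78 °C) to the disodium dianion F1. Its phosphonate-stabilised carbanion is inert at this temperature, so only the imide enolate should be alkylated by 13, giving the alkylated phosphonate imide F2 with the same auxiliary control. The potassium carbanion F3 of F2 (KN(SiMe3)2, 18-crown-6, THF, −78 °C) is then condensed with aldehyde 18 in a Still–Gennari olefination, which comes back to the route at imide 29.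

Step 4. The α-branched phosphonate may give poor control of the olefin geometry, so that an E/Z mixture that is hard to separate is carried on. The fallback is an aldol–elimination sequence under thermodynamic control. It sets out from bromide 7 and aldehyde 3. The lithium enolate of commercial 2-(trimethylsilyl)ethyl acetate (LiN(iPr)2, THF/DMPU, −78 °C → rt) is alkylated with 7 to 2-(trimethylsilyl)ethyl 6-methylhept-5-enoate F4. The lithium enolate F5 of this ester (LiN(iPr)2, THF, −78 °C) adds to 3 to give the β-hydroxy ester F6. Mesylation (MsCl, Et3N, CH2Cl2, 0 °C) gives the mesylate F7, and E1cB elimination with DBU should give mainly the more stable E-enoate, which comes back to the route at dienoate 11.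

Step 10. The weakly nucleophilic bis(trifluoroethyl) phosphonoacetate anion may react sluggishly with the bromide, so that acyl transfer from the imide or internal alkylation to a cyclopropane competes. The fallback attaches the auxiliary after the alkylation. It sets out from sodium carbanion 24 (from 23). Alkylation with commercial tert-butyl 4-bromobutanoate (NaI, DMF, 40 °C) gives the tert-butyl ester F8. CF3CO2H in CH2Cl2 cleaves it to the acid F9, at a stage where no acid-sensitive group is present yet. The mixed pivalic anhydride F10 (t-BuCOCl, Et3N, THF, −20 °C) is then treated with oxazolidinone 19 and LiCl, which comes back to the route at phosphonate imide 25.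

Further compounds
F1 | step 12 | disodium dianion of 25 (imide enolate and phosphonate carbanion) | [Na+].[Na+].[O-]/C(=C\CC[C-](C(=O)OC)P(=O)(OCC(F)(F)F)OCC(F)(F)F)N1[C@H](Cc2ccccc2)COC1=O
F2 | step 12 | (S)-alkylated phosphonate imide, 29 with CH[P(O)(OCH2CF3)2]CO2Me in place of the Z-enoate | O=C1OC[C@@H](Cc2ccccc2)N1C(=O)[C@H](C/C=C(\C)CC/C=C(\CCC=C(C)C)C(=O)OCC[Si](C)(C)C)CCC(C(=O)OC)P(=O)(OCC(F)(F)F)OCC(F)(F)F
F3 | step 12 | potassium carbanion of F2 | [K+].O=C1OC[C@@H](Cc2ccccc2)N1C(=O)[C@H](C/C=C(\C)CC/C=C(\CCC=C(C)C)C(=O)OCC[Si](C)(C)C)CC[C-](C(=O)OC)P(=O)(OCC(F)(F)F)OCC(F)(F)F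
F4 | step 4 | 2-(trimethylsilyl)ethyl 6-methylhept-5-enoate | CC(C)=CCCCC(=O)OCC[Si](C)(C)C
F5 | step 4 | lithium enolate of F4 | [Li+].[O-]C(=CCCC=C(C)C)OCC[Si](C)(C)C
F6 | step 4 | 2-(trimethylsilyl)ethyl (6E)-8-acetoxy-3-hydroxy-6-methyl-2-(4-methylpent-3-en-1-yl)oct-6-enoate (diastereomer mixture) | CC(=O)OC/C=C(\C)CCC(O)C(CCC=C(C)C)C(=O)OCC[Si](C)(C)C
F7 | step 4 | methanesulfonate of F6 | CC(=O)OC/C=C(\C)CCC(OS(C)(=O)=O)C(CCC=C(C)C)C(=O)OCC[Si](C)(C)C
F8 | step 10 | 6-tert-butyl 1-methyl 2-[bis(2,2,2-trifluoroethoxy)phosphoryl]hexanedioate | COC(=O)C(CCCC(=O)OC(C)(C)C)P(=O)(OCC(F)(F)F)OCC(F)(F)F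
F9 | step 10 | 5-[bis(2,2,2-trifluoroethoxy)phosphoryl]-6-methoxy-6-oxohexanoic acid | COC(=O)C(CCCC(=O)O)P(=O)(OCC(F)(F)F)OCC(F)(F)F
F10 | step 10 | mixed pivalic anhydride of F9 | COC(=O)C(CCCC(=O)OC(=O)C(C)(C)C)P(=O)(OCC(F)(F)F)OCC(F)(F)F
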